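**Retrosynthetic overview**

- Feature: in ring A (the benzo ring of the 2H-chromene) the methoxy carbon C5 lies between C4a and C6, which carry carbon, while C8a and C7, one atom further out, carry oxygen. Both the C4a–C8a bond and the C6–C7 bond are therefore aryne bonds polarised by the same C5–OMe group: oxygen adds to the far carbon, carbon to the near one.
- Last disconnection: the 1,2-diketone goes back to the deoxybenzoin by aerobic oxidation of the benzylic CH2.
- Key disconnection: C7–O and C6–C(=O) together, to the C6–C7 aryne of the chromene (from its 6-triflyloxy-7-trimethylsilyl precursor) and 4-(prenyloxy)phenylacetic acid, by aryne insertion into the carboxylic acid C–O bond.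
- Ring order: the pyran ring is the only ring made. It comes from the first aryne of a symmetric 2-methoxy-1,3-benzdiyne equivalent and prenal ([2+2], ring opening, oxa-6π closure). Ring A is bought as 2-methoxyresorcinol and ring B as 4-hydroxyphenylacetic acid.
- The benzdiyne equivalent comes from 2-methoxyresorcinol by dibromination, O-silylation, double retro-Brook shift and triflation.

Key step: step 6

Remark: chromene numbering is used for ring positions (O1, C2 with the gem-dimethyl group, C3=C4, C4a, C5 to C8, C8a). The target has no stereocentre; hydroperoxide 20 forms as a racemate whose configuration is lost in the same step.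

**Route**

Step 1
Reactants: 1 2-methoxyresorcinol (2-methoxybenzene-1,3-diol)
Product: 2 4,6-dibromo-2-methoxybenzene-1,3-diol
Conditions: NBS (2.0 equiv), MeCN, 0 °C to rt
Reagents that add atoms: N-bromosuccinimide, O=C1CCC(=O)N1Br
Why: Electrophilic aromatic bromination, in which C4 and C6 are each ortho to one hydroxyl and para to the other while C5 is meta to both, so two equivalents of NBS should brominate only the two doubly activated positions.

Step 2
Reactants: 2 4,6-dibromo-2-methoxybenzene-1,3-diol
Product: 3 1,5-dibromo-3-methoxy-2,4-bis(trimethylsilyloxy)benzene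
Conditions: (Me3Si)2NH, THF, reflux; concentrate
Reagents that add atoms: hexamethyldisilazane, C[Si](C)(C)N[Si](C)(C)C
Why: O-silylation of both phenols with hexamethyldisilazane should give the bis(trimethylsilyl ether) with ammonia as the only by-product, ready for the silyl shift.

Step 3
Reactants: 3 1,5-dibromo-3-methoxy-2,4-bis(trimethylsilyloxy)benzene
Product: 5 2-methoxy-4,6-bis(trimethylsilyl)-1,3-phenylene bis(trifluoromethanesulfonate), via dilithium bis(phenoxide) 4 (not isolated)
Conditions: n-BuLi (2.3 equiv), THF, −78 °C to rt; then Tf2O (2.4 equiv), −78 to 0 °C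
Reagents that add atoms: trifluoromethanesulfonic anhydride, O=S(=O)(OS(=O)(=O)C(F)(F)F)C(F)(F)F
Why: Bromine–lithium exchange places lithium ortho to each silyloxy group, a 1,3 oxygen-to-carbon silyl shift (retro-Brook rearrangement) gives bis(phenoxide) 4, and O-triflation then installs the ortho-silylaryl triflate motif twice, the standard sequence from ortho-bromophenols.

Step 4
Reactants: 5 2-methoxy-4,6-bis(trimethylsilyl)-1,3-phenylene bis(trifluoromethanesulfonate); 6 prenal (3-methylbut-2-enal)
Product: 10 5-methoxy-2,2-dimethyl-7-(trimethylsilyl)-2H-chromen-6-yl trifluoromethanesulfonate, via aryne 7 (not isolated), via benzoxete 8 (not isolated), via ortho-quinone methide 9 (not isolated)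
Conditions: CsF (1.0 equiv), prenal (5 equiv), MeCN, 25 to 50 °C
Reagents that add atoms: none
Why: Fluoride-triggered 1,2-elimination gives aryne 7, whose formal [2+2] addition to the aldehyde C=O (oxygen to the aryne carbon remote from the methoxy group, as for 3-methoxybenzyne) gives benzoxete 8, which opens to ortho-quinone methide 9 and closes by oxa-6π electrocyclisation to the 2,2-dimethyl-2H-chromene (the known aryne/enal chromene synthesis), while one equivalent of CsF and the faster desilylation of the more electron-poor bis(triflate) 5 should leave the second silyl triflate unit intact.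

Step 5
Reactants: 11 4-hydroxyphenylacetic acid; 12 prenyl bromide (1-bromo-3-methylbut-2-ene)
Product: 14 2-[4-(prenyloxy)phenyl]acetic acid, i.e. 2-{4-[(3-methylbut-2-en-1-yl)oxy]phenyl}acetic acid, via prenyl ester 13 (not isolated)
Conditions: K2CO3 (3 equiv), prenyl bromide (2.4 equiv), DMF, rt; then NaOH, MeOH/H2O, 50 °C; then 1 M HCl, 0 °C, to pH 4
Reagents that add atoms: sodium hydroxide, [Na+].[OH-]
Why: Williamson alkylation of both the phenoxide and the carboxylate gives ether-ester 13, and saponification (acyl–oxygen cleavage by hydroxide) then removes only the ester prenyl group, so no phenol-versus-acid selectivity is needed.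

Step 6
Reactants: 10 5-methoxy-2,2-dimethyl-7-(trimethylsilyl)-2H-chromen-6-yl trifluoromethanesulfonate; 14 2-[4-(prenyloxy)phenyl]acetic acid
Product: 19 1-(7-hydroxy-5-methoxy-2,2-dimethyl-2H-chromen-6-yl)-2-[4-(prenyloxy)phenyl]ethanone, via caesium carboxylate 15 (not isolated), via chromenyl aryne 16 (not isolated), via C6 aryl anion 17 (not isolated), via benzoxete alkoxide 18 (not isolated)
Conditions: 14 (2 equiv), Cs2CO3 (1 equiv), MeOH, rt, evaporate, dry (toluene azeotrope); then 10 (1 equiv), CsF (3 equiv), THF, sealed tube, 110 °C; 1 M HCl work-up, 0 °C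
Reagents that add atoms: none
Why: Fluoride attacks silicon at C7 and triflate leaves from C6 to give aryne 16; the carboxylate oxygen of 15 adds to C7, the resulting C6 carbanion 17 attacks the new ester carbonyl to give the four-membered alkoxide 18, and this opens to the C6 ketone and C7 phenoxide, an anionic Fries-type 1,3-acyl shift. The closest known reaction is the insertion of arynes from ortho-silylaryl triflates into the C–O bond of carboxylic acids, which gives ortho-hydroxyaryl ketones. No ring persists (the four-membered ring of 18 closes by a 4-exo-trig attack and reopens) and no stereocentre is formed. The step needs oxygen at C7 and not at C6: the inductively withdrawing C5–OMe group next to C6 polarises the aryne so that the nucleophile attacks the remote terminus C7 and the negative charge develops at C6, the same bias as in 3-methoxybenzyne. It also needs acyl capture to outrun quenching of the C6 anion, which the preformed dry caesium salt (no acidic O–H), the aprotic medium and the high temperature should favour. The excess of carboxylate should keep the product phenoxide and the prenyl alkene from competing for the aryne.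

Step 7
Reactants: 19 1-(7-hydroxy-5-methoxy-2,2-dimethyl-2H-chromen-6-yl)-2-[4-(prenyloxy)phenyl]ethanone
Product: 21 ficucaricone C, 1-(7-hydroxy-5-methoxy-2,2-dimethyl-2H-chromen-6-yl)-2-[4-(prenyloxy)phenyl]ethane-1,2-dione, via alpha-hydroperoxy ketone 20 (not isolated)
Conditions: Cs2CO3 (3 equiv), air (O2 balloon if slow), DMF, rt; aq. NH4Cl work-up
Reagents that add atoms: dioxygen, O=O
Why: Base-mediated autoxidation of a deoxybenzoin, in which the caesium enolate of the CH2 between carbonyl and aryl combines with O2 to give alpha-hydroperoxide 20, which loses water by Kornblum–DeLaMare-type elimination to the 1,2-diketone, while triplet oxygen should leave the chromene and prenyl alkenes untouched.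

**Compound list**

1 | 2-methoxyresorcinol (2-methoxybenzene-1,3-diol) | COc1c(O)cccc1O | starting material
2 | 4,6-dibromo-2-methoxybenzene-1,3-diol | COc1c(O)c(Br)cc(Br)c1O | intermediate
3 | 1,5-dibromo-3-methoxy-2,4-bis(trimethylsilyloxy)benzene | COc1c(O[Si](C)(C)C)c(Br)cc(Br)c1O[Si](C)(C)C | intermediate
4 | dilithium 2-methoxy-4,6-bis(trimethylsilyl)benzene-1,3-bis(olate) | [Li+].[Li+].COc1c([O-])c([Si](C)(C)C)cc([Si](C)(C)C)c1[O-] | intermediate
5 | 2-methoxy-4,6-bis(trimethylsilyl)-1,3-phenylene bis(trifluoromethanesulfonate) | COc1c(OS(=O)(=O)C(F)(F)F)c([Si](C)(C)C)cc([Si](C)(C)C)c1OS(=O)(=O)C(F)(F)F | intermediate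
6 | prenal (3-methylbut-2-enal) | CC(C)=CC=O | starting material
7 | 3,4-didehydro-2-methoxy-6-(trimethylsilyl)phenyl trifluoromethanesulfonate (first aryne) | COC1=C(OS(=O)(=O)C(F)(F)F)C([Si](C)(C)C)=CC#C1 | intermediate
8 | 3-methoxy-2-(2-methylprop-1-en-1-yl)-5-(trimethylsilyl)-2H-benzo[b]oxet-4-yl trifluoromethanesulfonate | COc1c(OS(=O)(=O)C(F)(F)F)c([Si](C)(C)C)cc2OC(C=C(C)C)c12 | intermediate
9 | 2-methoxy-3-(3-methylbut-2-en-1-ylidene)-4-oxo-6-(trimethylsilyl)cyclohexa-1,5-dien-1-yl trifluoromethanesulfonate (ortho-quinone methide) | COC1=C(OS(=O)(=O)C(F)(F)F)C([Si](C)(C)C)=CC(=O)C1=CC=C(C)C | intermediate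
10 | 5-methoxy-2,2-dimethyl-7-(trimethylsilyl)-2H-chromen-6-yl trifluoromethanesulfonate | COc1c2C=CC(C)(C)Oc2cc([Si](C)(C)C)c1OS(=O)(=O)C(F)(F)F | intermediate
11 | 4-hydroxyphenylacetic acid | OC(=O)Cc1ccc(O)cc1 | starting material
12 | prenyl bromide (1-bromo-3-methylbut-2-ene) | CC(C)=CCBr | starting material
13 | 3-methylbut-2-en-1-yl 2-[4-(prenyloxy)phenyl]acetate | CC(C)=CCOC(=O)Cc1ccc(OCC=C(C)C)cc1 | intermediate
14 | 2-[4-(prenyloxy)phenyl]acetic acid | OC(=O)Cc1ccc(OCC=C(C)C)cc1 | intermediate
15 | caesium 2-[4-(prenyloxy)phenyl]acetate | [Cs+].[O-]C(=O)Cc1ccc(OCC=C(C)C)cc1 | intermediate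
16 | 6,7-didehydro-5-methoxy-2,2-dimethyl-2H-chromene (second aryne) | COC1=C2C=CC(C)(C)OC2=CC#C1 | intermediate
17 | caesium 5-methoxy-2,2-dimethyl-7-{[4-(prenyloxy)phenyl]acetoxy}-2H-chromen-6-ide | [Cs+].COc1[c-]c(OC(=O)Cc3ccc(OCC=C(C)C)cc3)cc2OC(C)(C)C=Cc12 | intermediate
18 | caesium alkoxide of the four-membered oxete fused at C6–C7 of the chromene, carrying the 4-(prenyloxy)benzyl group on the alkoxide carbon | [Cs+].COc1c2C=CC(C)(C)Oc2cc2OC([O-])(Cc3ccc(OCC=C(C)C)cc3)c12 | intermediate
19 | 1-(7-hydroxy-5-methoxy-2,2-dimethyl-2H-chromen-6-yl)-2-[4-(prenyloxy)phenyl]ethanone | COc1c2C=CC(C)(C)Oc2cc(O)c1C(=O)Cc1ccc(OCC=C(C)C)cc1 | intermediate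
20 | 2-hydroperoxy-1-(7-hydroxy-5-methoxy-2,2-dimethyl-2H-chromen-6-yl)-2-[4-(prenyloxy)phenyl]ethanone (racemic) | COc1c2C=CC(C)(C)Oc2cc(O)c1C(=O)C(OO)c1ccc(OCC=C(C)C)cc1 | intermediate
21 | ficucaricone C | COc1c2c(cc(O)c1C(=O)C(=O)c1ccc(OCC=C(C)C)cc1)OC(C)(C)C=C2 | target

**Step count and risks**

Total step count: 7. Longest linear sequence: 6 (steps 1, 2, 3, 4, 6, 7); step 5 is a one-step side branch.

Steps most likely to fail:

1. Step 6. The C6 carbanion may be quenched before the acyl shift, either by intramolecular proton abstraction from the acidic benzylic CH2 of the new aryl ester (six-membered transition state) or by adventitious water. That would leave only the C7 aryl ester (simple O-arylation). The product phenoxide or a prenyl alkene (ene reaction) may also consume a second aryne. Fallback, setting out from 10 and returning at 19: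
   - Aryne generation from 10 with CsF in DMF at rt, then aqueous work-up, should give 7-hydroxy-5-methoxy-2,2-dimethyl-2H-chromene-6-carbaldehyde F1. This is the known aryne insertion into the formyl C=O of DMF followed by hydrolysis, with the same methoxy-controlled regiochemistry.
   - Separately, 4-hydroxybenzyl alcohol is O-prenylated with 12 and K2CO3 in acetone to [4-(prenyloxy)phenyl]methanol F2. MsCl, Et3N and LiCl in THF convert it to 1-(chloromethyl)-4-(prenyloxy)benzene F3, and Mg in Et2O at 0 °C gives 4-(prenyloxy)benzylmagnesium chloride F4.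
   - Addition of excess F4 to F1 (the first equivalent deprotonates the phenol) should give the racemic diol 6-{1-hydroxy-2-[4-(prenyloxy)phenyl]ethyl}-5-methoxy-2,2-dimethyl-2H-chromen-7-ol F5.
   - Oxidation of the benzylic carbinol of F5 with MnO2 in CH2Cl2 gives 19.

2. Step 4. Control over fluoride may be lost, so that 10 releases its own aryne and oligomerises. The carbonyl [2+2] capture may also be inefficient, because prenal can be gamma-deprotonated by fluoride, can react by ene pathways, or its ortho-quinone methide 9 can be intercepted by a second aryne. Fallback, setting out from 5 and returning at 10: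
   - CsF (1 equiv) in DMF as solvent-level arynophile without enolisable protons, then aqueous work-up, should give 3-formyl-4-hydroxy-2-methoxy-6-(trimethylsilyl)phenyl trifluoromethanesulfonate F6.
   - Condensation of F6 with 2-methylprop-1-enylboronic acid and catalytic dibenzylamine in dioxane at 90 °C (Petasis-type alkenyl transfer, amine elimination, oxa-6π closure) should give 10 without fluoride present.

3. Step 7. Over-oxidation may occur by C–C cleavage of hydroperoxide 20, or of the diketone by hydroperoxide anion, to the two carboxylic acids. Enolisation may also stall, because the C7 phenoxide forms first and deactivates the ketone. Fallback, setting out from 19 and returning at 21: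
   - The phenoxide–enolate dianion is formed with KN(SiMe3)2 (2.2 equiv) in THF at −78 °C and hydroxylated with 2-(phenylsulfonyl)-3-phenyloxaziridine to the racemic benzoin 2-hydroxy-1-(7-hydroxy-5-methoxy-2,2-dimethyl-2H-chromen-6-yl)-2-[4-(prenyloxy)phenyl]ethanone F7.
   - MnO2 in CH2Cl2 then oxidises F7 to 21. This replaces the peroxide pathway by stoichiometric oxygen transfer followed by an alcohol oxidation.

Further compounds
F1 | step 6 | 7-hydroxy-5-methoxy-2,2-dimethyl-2H-chromene-6-carbaldehyde | COc1c2C=CC(C)(C)Oc2cc(O)c1C=O
F2 | step 6 | [4-(prenyloxy)phenyl]methanol | OCc1ccc(OCC=C(C)C)cc1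
F3 | step 6 | 1-(chloromethyl)-4-(prenyloxy)benzene | ClCc1ccc(OCC=C(C)C)cc1
F4 | step 6 | 4-(prenyloxy)benzylmagnesium chloride | Cl[Mg]Cc1ccc(OCC=C(C)C)cc1
F5 | step 6 | 6-{1-hydroxy-2-[4-(prenyloxy)phenyl]ethyl}-5-methoxy-2,2-dimethyl-2H-chromen-7-ol (racemic) | COc1c2C=CC(C)(C)Oc2cc(O)c1C(O)Cc1ccc(OCC=C(C)C)cc1
F6 | step 4 | 3-formyl-4-hydroxy-2-methoxy-6-(trimethylsilyl)phenyl trifluoromethanesulfonate | COc1c(C=O)c(O)cc([Si](C)(C)C)c1OS(=O)(=O)C(F)(F)F
F7 | step 7 | 2-hydroxy-1-(7-hydroxy-5-methoxy-2,2-dimethyl-2H-chromen-6-yl)-2-[4-(prenyloxy)phenyl]ethanone (racemic) | COc1c2C=CC(C)(C)Oc2cc(O)c1C(=O)C(O)c1ccc(OCC=C(C)C)cc1
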